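In a one-step world I multiply one rate by the time. This flask has two clocks: the partner decays while the catalyst cycles.

substrate 0.50 mM; partner 5.00 equiv; free catalyst 3.4 mol%

    substrate + free catalyst → catalyst intermediate A (k1 = 2.6 × 10⁵ M⁻¹ s⁻¹)
    catalyst intermediate A ⇌ catalyst intermediate B (K2 = 0.35, k2 = 270 s⁻¹)
    partner + catalyst intermediate B ⇌ catalyst intermediate C (K3 = 15000 M⁻¹, k3 = 9000 M⁻¹ s⁻¹)
    catalyst intermediate C → free catalyst + product (k4 = 6.3 s⁻¹)
    partner → decomposed reagent (k5 = 0.39 s⁻¹)

- the form that holds most of the catalyst when 30% of the substrate are converted (catalyst intermediate C / catalyst intermediate A / free catalyst / catalyst intermediate B)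
- its share of the catalyst then

Step 2 runs at 270 s⁻¹, faster than capture by the partner at 22 s⁻¹, so I treat catalyst intermediates A and B as one equilibrated pool, with B a fraction 0.259 of it. Catalyst intermediate C returns to the pool at 0.600 s⁻¹ and goes on at 6.3 s⁻¹. The pool therefore empties for good at 5.33 s⁻¹ with the partner as charged, and that rate decays at 0.39 s⁻¹.

With the substrate as charged, each cycle also costs a fixed 0.166 s in catalyst intermediate C and free catalyst. The product of rate and fixed time is the load, 0.886. A cycle lasts the inverse of the falling rate plus the fixed time, and this integrates in closed form to 9.78 cycles. That figure is the turnover budget: ln(1 + load), divided by the decay constant times the fixed time.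

Two extremes can be solved in the head for the resting state, the form holding most catalyst:

| Partner | A | B | C and free catalyst |
|---|---|---|---|
| as charged, held | 39.3% | 13.7% | 47.0% |
| none | 74.1% | 25.9% | 0% |

I expect the real flask between them, moving down the table as the partner decays. At the asked conversion, one catalyst load of substrate sits on the catalyst, so 7.82 cycles are spent and 1.95 remain. By this reckoning 15.3% of the partner is left, and I commit to catalyst intermediate A at 65.2%.

The forecast gives catalyst intermediate A at 68%, in its words “a rough mental integration rather than an exact result”.

The flask gives catalyst intermediate A at 67.4%, reached at 5.42 s, against my 65.2%. At 5.00 s, before the asked conversion, this flask already has 12.5% of its partner, less than the 15.3% I reckoned for that conversion. The budget times the loading is 33.2% of the substrate as product. At 100 s the flask holds 31.1% product, with 65.5% of the substrate left.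

The constants used here were chosen freely; the run is a simulation.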